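**Retrosynthetic overview**

1. The target is a bicyclo[3.2.1]octan-8-one (C1 allyl bridgehead, C2 H2, C3 OMe, C4 OH, C5 OMe bridgehead, C6 aryl, C7 methyl, C8 C=O). It ends with O3-methylation of the exo-cis-3,4-diol, which comes from exo-face osmylation of the C3=C4 alkene of 15; the allyl group is carried as a silyl-capped propargyl group (inert to OsO4) and unmasked by semihydrogenation.
2. Key disconnections, all in one flask: C1–C2 (ring-closing Tsuji–Trost alkylation), C5–C4 (aldol) and C6–aryl (conjugate addition). This is a formal [3+3] annulation of acrolein, as a 1,3-bis-electrophile, across the α,α′-positions of cyclopentenone 9, with the aryl Grignard as third component.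
3. Enabling feature: the C8 carbonyl lies between C1 and C5. Once the aldol has made C5 quaternary (OMe plus side chain), the ketone can enolise only at C1. The C5 side chain is 1,3-cis to C1 across the five-membered ring C1–C8–C5–C6–C7 and can reach C1 only with its terminal carbon C2, closing the six-membered ring C1–C2–C3–C4–C5–C8.
4. Enone 9 comes from 3-methylcyclopent-2-enone by asymmetric copper hydride reduction/alkylation (sets C7, the only reagent-controlled stereocentre), dehydrogenation, epoxidation and methanolysis.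
5. Ring order: the cyclopentane ring is bought; the six- and seven-membered rings close together in the key step; C6, C5, C1, C3 and C4 are all relayed from C7.

Key step: step 5

Remark on numbering: all bicyclic compounds are numbered as in line 1 of the overview.
Assumption: the copper hydride of (S)-p-tol-BINAP is taken to give the (3S) enol ether 3; if the sense of induction is the opposite, the (R)-ligand is used.

**Route**

Step 1
Reactants: 1 3-methylcyclopent-2-en-1-one; 2 (3-bromoprop-1-yn-1-yl)tri(propan-2-yl)silane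
Product: 4 (2R,3S)-3-methyl-2-[3-(triisopropylsilyl)prop-2-yn-1-yl]cyclopentan-1-one, via silyl enol ether 3 (not isolated)
Conditions: CuCl (5 mol %), NaOtBu (5 mol %), (S)-p-tol-BINAP (5 mol %), Ph2SiH2 (1.0 equiv), toluene, 0 °C; then Bu4N[Ph3SiF2], 2, CH2Cl2/THF, 23 °C
Reagents that add atoms: none
Why: Asymmetric conjugate reduction by a chiral bisphosphine copper hydride (monovalent copper) sets C3 under catalyst control and gives the regiodefined silyl enol ether, whose fluoride-released enolate is alkylated anti to the C3 methyl (substrate control) to give the trans ketone; the bulky silyl cap blocks SN2′ attack on the propargylic bromide.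

Step 2
Reactants: 4 (2R,3S)-3-methyl-2-[3-(triisopropylsilyl)prop-2-yn-1-yl]cyclopentan-1-one
Product: 6 (4S,5R)-4-methyl-5-[3-(triisopropylsilyl)prop-2-yn-1-yl]cyclopent-2-en-1-one, via lithium enolate 5 (not isolated)
Conditions: LiN(iPr)2, THF, −78 °C; then PhS(Cl)=NtBu, −78 °C
Reagents that add atoms: none
Why: Kinetic deprotonation at the unsubstituted α-CH2 followed by Mukaiyama dehydrogenation (S-sulfinimidoylation, then syn-elimination) should place the enone on the side remote from the two substituents; no stereocentre is formed and C4 and C5 are untouched.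

Step 3
Reactants: 6 (4S,5R)-4-methyl-5-[3-(triisopropylsilyl)prop-2-yn-1-yl]cyclopent-2-en-1-one
Product: 7 (1S,3R,4R,5S)-4-methyl-3-[3-(triisopropylsilyl)prop-2-yn-1-yl]-6-oxabicyclo[3.1.0]hexan-2-one
Conditions: H2O2 (30 % aq.), NaOH (cat.), MeOH, 0 °C
Reagents that add atoms: hydrogen peroxide, OO
Why: Weitz–Scheffer nucleophilic epoxidation of the enone, in which hydroperoxide adds to the β-carbon anti to the adjacent methyl so that the epoxide should form trans to it (this configuration is erased in step 4).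

Step 4
Reactants: 7 (1S,3R,4R,5S)-4-methyl-3-[3-(triisopropylsilyl)prop-2-yn-1-yl]-6-oxabicyclo[3.1.0]hexan-2-one
Product: 9 (4S,5R)-2-methoxy-4-methyl-5-[3-(triisopropylsilyl)prop-2-yn-1-yl]cyclopent-2-en-1-one, via hydroxy methoxy ketone 8 (not isolated)
Conditions: NaOMe (0.5 equiv), MeOH, 0 to 23 °C
Reagents that add atoms: methanol, CO
Why: Methoxide should open the α,β-epoxy ketone at the carbonyl-activated α-carbon (SN2) and the resulting β-hydroxy ketone lose water by E1cB, the usual conversion of epoxy ketones into α-alkoxy enones; no new stereocentre is formed and C4 lies outside the reacting system.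

Step 5
Reactants: 9 (4S,5R)-2-methoxy-4-methyl-5-[3-(triisopropylsilyl)prop-2-yn-1-yl]cyclopent-2-en-1-one; 10 (3,4,5-trimethoxyphenyl)magnesium bromide; 11 acrolein
Product: 15 (1R,5S,6R,7S)-5-methoxy-7-methyl-1-[3-(triisopropylsilyl)prop-2-yn-1-yl]-6-(3,4,5-trimethoxyphenyl)bicyclo[3.2.1]oct-3-en-8-one, via magnesium enolate 12 (not isolated), via magnesium aldolate 13 (not isolated), via allylic carbonate 14 (not isolated)
Conditions: 10 (1.1 equiv), CuBr·SMe2 (10 mol %), THF, −78 to −40 °C; 11 (1.2 equiv), −78 °C; ClCO2Me (1.2 equiv), −78 to 0 °C; then Pd(PPh3)4 (5 mol %), iPr2NEt (2 equiv), 0 to 50 °C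
Reagents that add atoms: none
Why: Copper-catalysed 1,4-addition of 10 (anti to the methyl-bearing carbon, the future C7) gives the regiodefined enolate 12, which adds to the aldehyde of 11 anti to the new aryl group (three-component conjugate addition–aldol coupling) and is capped as carbonate 14; zerovalent palladium then ionises 14 (Tsuji–Trost allylic alkylation), the magnesium halide/amine pair and the released methoxide enolise the only α-C–H left, and the enolate carbon attacks the unsubstituted allyl terminus to form C1–C2. The closest known reaction type is the palladium-catalysed α,α′-bicycloannulation of cyclic ketones with allylic bis-electrophiles, here with acrolein serving as the 1,3-bis-electrophile. The bond closes the six-membered ring C1–C2–C3–C4–C5–C8 and with it the seven-membered ring C1–C2–C3–C4–C5–C6–C7 in a 6-endo attack on the anti π-allyl, since attack at the inner terminus would give a four-membered ring. C6 is controlled by the C7 methyl (aryl enters trans), C5 by the C6 aryl (aldehyde enters trans), and C1 by the tether, which can bond only on the ring face that carries it and so turns the propargyl group outward; the carbinol centre of 14 is erased on ionisation, so both epimers converge. The step needs C- over O-allylation and access to the anti allyl: an O-allylated enol ether would re-ionise under palladium, halide in the flask speeds syn/anti exchange, and β-hydride loss to a diene is excluded because C5 is quaternary.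

Step 6
Reactants: 15 (1R,5S,6R,7S)-5-methoxy-7-methyl-1-[3-(triisopropylsilyl)prop-2-yn-1-yl]-6-(3,4,5-trimethoxyphenyl)bicyclo[3.2.1]oct-3-en-8-one
Product: 16 (1R,5S,6R,7S)-5-methoxy-7-methyl-1-(prop-2-yn-1-yl)-6-(3,4,5-trimethoxyphenyl)bicyclo[3.2.1]oct-3-en-8-one
Conditions: Bu4NF, THF, 0 °C
Reagents that add atoms: none
Why: Fluoride-mediated protodesilylation of the alkynylsilane; the bridged ketone has no α-hydrogen and no stereocentre is touched.

Step 7
Reactants: 16 (1R,5S,6R,7S)-5-methoxy-7-methyl-1-(prop-2-yn-1-yl)-6-(3,4,5-trimethoxyphenyl)bicyclo[3.2.1]oct-3-en-8-one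
Product: 17 (1S,3R,4R,5R,6R,7S)-3,4-dihydroxy-5-methoxy-7-methyl-1-(prop-2-yn-1-yl)-6-(3,4,5-trimethoxyphenyl)bicyclo[3.2.1]octan-8-one
Conditions: OsO4 (5 mol %), NMO, acetone/H2O, 23 °C
Reagents that add atoms: N-methylmorpholine N-oxide, C[N+]1([O-])CCOCC1; water, O
Why: Catalytic OsO4/NMO syn-dihydroxylation should occur on the exo face of the C3=C4 alkene (the endo face is covered by the C6–C7 bridge and its endo C7 methyl), setting C3 and C4 together as the exo-cis-diol, while the terminal alkyne reacts far more slowly than an alkene.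

Step 8
Reactants: 17 (1S,3R,4R,5R,6R,7S)-3,4-dihydroxy-5-methoxy-7-methyl-1-(prop-2-yn-1-yl)-6-(3,4,5-trimethoxyphenyl)bicyclo[3.2.1]octan-8-one
Product: 18 (1S,3R,4R,5R,6R,7S)-3,4-dihydroxy-5-methoxy-7-methyl-1-(prop-2-en-1-yl)-6-(3,4,5-trimethoxyphenyl)bicyclo[3.2.1]octan-8-one
Conditions: H2 (1 atm), Pd/CaCO3 poisoned with Pb(OAc)2, quinoline, EtOAc, 23 °C
Reagents that add atoms: none
Why: Lindlar semihydrogenation of the terminal alkyne should unmask the allyl group only after the osmylation that it would not have survived; no stereocentre is involved.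

Step 9
Reactants: 18 (1S,3R,4R,5R,6R,7S)-3,4-dihydroxy-5-methoxy-7-methyl-1-(prop-2-en-1-yl)-6-(3,4,5-trimethoxyphenyl)bicyclo[3.2.1]octan-8-one
Product: 20 (1S,3R,4R,5R,6R,7S)-4-hydroxy-3,5-dimethoxy-7-methyl-1-(prop-2-en-1-yl)-6-(3,4,5-trimethoxyphenyl)bicyclo[3.2.1]octan-8-one, via stannylene acetal 19 (not isolated)
Conditions: Bu2SnO, toluene, reflux (−H2O); then MeI, CsF, DMF, 40 °C
Reagents that add atoms: iodomethane, CI
Why: Regioselective O-alkylation of a cis-diol through its dibutylstannylene acetal should methylate the equatorial O3 and not the axial O4 beside the quaternary C5 (as in carbohydrate cis-diols), and the mild fluoride conditions avoid retro-aldol of the C4 β-hydroxy ketone; no stereocentre changes.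

**Compound list**

1 | 3-methylcyclopent-2-en-1-one | CC1=CC(=O)CC1 | starting material
2 | (3-bromoprop-1-yn-1-yl)tri(propan-2-yl)silane | BrCC#C[Si](C(C)C)(C(C)C)C(C)C | starting material
3 | {[(3S)-3-methylcyclopent-1-en-1-yl]oxy}diphenylsilane | C[C@H]1CCC(O[SiH](c2ccccc2)c2ccccc2)=C1 | intermediate (not isolated)
4 | (2R,3S)-3-methyl-2-[3-(triisopropylsilyl)prop-2-yn-1-yl]cyclopentan-1-one (2,3-trans) | CC(C)[Si](C(C)C)(C(C)C)C#CC[C@H]1C(=O)CC[C@@H]1C | intermediate
5 | kinetic lithium enolate of 4 (enolised toward the CH2 side; both stereocentres of 4 kept) | CC(C)[Si](C(C)C)(C(C)C)C#CC[C@H]1C(O[Li])=CC[C@@H]1C | intermediate (not isolated)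
6 | (4S,5R)-4-methyl-5-[3-(triisopropylsilyl)prop-2-yn-1-yl]cyclopent-2-en-1-one (4,5-trans) | CC(C)[Si](C(C)C)(C(C)C)C#CC[C@H]1C(=O)C=C[C@@H]1C | intermediate
7 | (1S,3R,4R,5S)-4-methyl-3-[3-(triisopropylsilyl)prop-2-yn-1-yl]-6-oxabicyclo[3.1.0]hexan-2-one (epoxide trans to the methyl) | CC(C)[Si](C(C)C)(C(C)C)C#CC[C@H]1C(=O)[C@H]2O[C@H]2[C@@H]1C | intermediate
8 | 3-hydroxy-2-methoxy-4-methyl-5-[3-(triisopropylsilyl)prop-2-yn-1-yl]cyclopentan-1-one (2-OMe and 3-OH trans; 3-OH trans to the 4-methyl) | CC(C)[Si](C(C)C)(C(C)C)C#CC[C@H]1C(=O)[C@H](OC)[C@@H](O)[C@@H]1C | intermediate (not isolated)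
9 | (4S,5R)-2-methoxy-4-methyl-5-[3-(triisopropylsilyl)prop-2-yn-1-yl]cyclopent-2-en-1-one | CC(C)[Si](C(C)C)(C(C)C)C#CC[C@H]1C(=O)C(OC)=C[C@@H]1C | intermediate
10 | (3,4,5-trimethoxyphenyl)magnesium bromide (commercial THF solution) | COc1cc([Mg]Br)cc(OC)c1OC | starting material
11 | acrolein (prop-2-enal) | C=CC=O | starting material
12 | bromomagnesium enolate of the 3-aryl-2-methoxycyclopentanone (aryl trans to the methyl) | CC(C)[Si](C(C)C)(C(C)C)C#CC[C@H]1C(O[Mg]Br)=C(OC)[C@@H](c2cc(OC)c(OC)c(OC)c2)[C@@H]1C | intermediate (not isolated)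
13 | bromomagnesium aldolate: 2-(1-oxidoallyl)-2-methoxy-3-aryl-4-methyl-5-(silylpropargyl)cyclopentanone (side chain trans to the aryl, cis to the methyl; carbinol carbon both epimers) | CC(C)[Si](C(C)C)(C(C)C)C#CC[C@H]1C(=O)[C@](OC)(C(O[Mg]Br)C=C)[C@@H](c2cc(OC)c(OC)c(OC)c2)[C@@H]1C | intermediate (not isolated)
14 | methyl carbonate of aldol 13 (allylic methyl carbonate; carbinol carbon both epimers) | CC(C)[Si](C(C)C)(C(C)C)C#CC[C@H]1C(=O)[C@](OC)(C(OC(=O)OC)C=C)[C@@H](c2cc(OC)c(OC)c(OC)c2)[C@@H]1C | intermediate (not isolated)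
15 | (1R,5S,6R,7S)-5-methoxy-7-methyl-1-[3-(triisopropylsilyl)prop-2-yn-1-yl]-6-(3,4,5-trimethoxyphenyl)bicyclo[3.2.1]oct-3-en-8-one (aryl exo, methyl endo) | CC(C)[Si](C(C)C)(C(C)C)C#CC[C@@]12CC=C[C@@](OC)(C1=O)[C@@H](c1cc(OC)c(OC)c(OC)c1)[C@@H]2C | intermediate
16 | (1R,5S,6R,7S)-5-methoxy-7-methyl-1-(prop-2-yn-1-yl)-6-(3,4,5-trimethoxyphenyl)bicyclo[3.2.1]oct-3-en-8-one | C#CC[C@@]12CC=C[C@@](OC)(C1=O)[C@@H](c1cc(OC)c(OC)c(OC)c1)[C@@H]2C | intermediate
17 | (1S,3R,4R,5R,6R,7S)-3,4-dihydroxy-5-methoxy-7-methyl-1-(prop-2-yn-1-yl)-6-(3,4,5-trimethoxyphenyl)bicyclo[3.2.1]octan-8-one (both OH exo) | C#CC[C@@]12C[C@@H](O)[C@@H](O)[C@@](OC)(C1=O)[C@@H](c1cc(OC)c(OC)c(OC)c1)[C@@H]2C | intermediate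
18 | (1S,3R,4R,5R,6R,7S)-3,4-dihydroxy-5-methoxy-7-methyl-1-(prop-2-en-1-yl)-6-(3,4,5-trimethoxyphenyl)bicyclo[3.2.1]octan-8-one | C=CC[C@@]12C[C@@H](O)[C@@H](O)[C@@](OC)(C1=O)[C@@H](c1cc(OC)c(OC)c(OC)c1)[C@@H]2C | intermediate
19 | 3,4-O-dibutylstannylene acetal of 18 | C=CC[C@@]12C[C@H]3O[Sn](CCCC)(CCCC)O[C@H]3[C@@](OC)(C1=O)[C@@H](c1cc(OC)c(OC)c(OC)c1)[C@@H]2C | intermediate (not isolated)
20 | (1S,3R,4R,5R,6R,7S)-4-hydroxy-3,5-dimethoxy-7-methyl-1-(prop-2-en-1-yl)-6-(3,4,5-trimethoxyphenyl)bicyclo[3.2.1]octan-8-one | C=CC[C@@]12C[C@@H](OC)[C@@H](O)[C@@](OC)(C1=O)[C@@H](c1cc(OC)c(OC)c(OC)c1)[C@@H]2C | target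

**Step count and risks**

Total step count: 9. Longest linear sequence: 9 steps (1 to 20).

Steps most likely to fail:

1. Step 5. The palladium stage may not turn over in the crude mixture: syn-to-anti equilibration of a π-allyl with a quaternary neighbour may be slow, methoxide may capture the allyl, or copper and magnesium salts may inhibit the catalyst. The copper-catalysed aryl addition to an α-alkoxy enone may also leak into 1,2-addition. The fallback sets out from 9 and returns at 15, replacing the allylic alkylation by a Michael ring closure of the same bond. The conjugate arylation/acrolein aldol is run alone and quenched cold with AcOH to give β-hydroxy ketone F1 (both carbinol epimers). Dess–Martin periodinane then gives vinyl ketone F2. KN(SiMe3)2 (THF, −78 °C) forms the only possible enolate, which closes by 6-endo-trig Michael addition onto the enone terminus (again C1–C2); the resulting C4 enolate is trapped in the same flask with PhNTf2 as enol triflate F3. Reduction with Pd(OAc)2/PPh3, Bu3N and HCO2H should give alkene 15.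

2. Step 9. Alkylation may occur at O4 or twice, or the alkoxide may cleave the β-hydroxy ketone by retro-aldol. The fallback sets out from 18 and returns at 20, differentiating the two hydroxyls by the axial-ester rule of cis-diol orthoester hydrolysis. MeC(OMe)3 with catalytic camphorsulfonic acid gives cyclic orthoacetate F4. Brief aqueous AcOH opens it to the axial 4-O-acetate F5, leaving the equatorial 3-OH free. Methylation under non-basic conditions (MeOTf, 2,6-di-tert-butyl-4-methylpyridine) gives acetate methyl ether F6, and K2CO3/MeOH at 0 °C removes the acetate to give 20.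

3. Step 4. Methoxide may open the epoxide at the β-carbon, or epimerise the methyl-bearing carbon through the extended dienolate before dehydration is complete. The fallback sets out from 6 and returns at 9, fixing the oxygen position by cross-coupling. α-Iodination of the enone (I2, pyridine, CH2Cl2) gives 2-iodoenone F7. Ullmann-type vinyl C–O coupling with methanol (CuI cat., 3,4,7,8-tetramethyl-1,10-phenanthroline, Cs2CO3, MeOH/toluene, 80 °C) should give 9.

Further compounds
F1 | step 5 | 2-(1-hydroxyprop-2-en-1-yl)-2-methoxy-4-methyl-5-[3-(triisopropylsilyl)prop-2-yn-1-yl]-3-(3,4,5-trimethoxyphenyl)cyclopentan-1-one (ring stereochemistry as in 14; carbinol both epimers) | CC(C)[Si](C(C)C)(C(C)C)C#CC[C@H]1C(=O)[C@](OC)(C(O)C=C)[C@@H](c2cc(OC)c(OC)c(OC)c2)[C@@H]1C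
F2 | step 5 | 2-acryloyl-2-methoxy-4-methyl-5-[3-(triisopropylsilyl)prop-2-yn-1-yl]-3-(3,4,5-trimethoxyphenyl)cyclopentan-1-one (ring stereochemistry as in 14) | CC(C)[Si](C(C)C)(C(C)C)C#CC[C@H]1C(=O)[C@](OC)(C(=O)C=C)[C@@H](c2cc(OC)c(OC)c(OC)c2)[C@@H]1C
F3 | step 5 | 5-methoxy-7-methyl-8-oxo-1-[3-(triisopropylsilyl)prop-2-yn-1-yl]-6-(3,4,5-trimethoxyphenyl)bicyclo[3.2.1]oct-3-en-4-yl trifluoromethanesulfonate (stereochemistry as in 15) | CC(C)[Si](C(C)C)(C(C)C)C#CC[C@@]12CC=C(OS(=O)(=O)C(F)(F)F)[C@@](OC)(C1=O)[C@@H](c1cc(OC)c(OC)c(OC)c1)[C@@H]2C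
F4 | step 9 | 3,4-O-(1-methoxyethylidene) cyclic orthoacetate of 18 (orthoester carbon both epimers) | C=CC[C@@]12C[C@H]3OC(C)(OC)O[C@H]3[C@@](OC)(C1=O)[C@@H](c1cc(OC)c(OC)c(OC)c1)[C@@H]2C
F5 | step 9 | 4-O-acetyl derivative of 18 (3-OH free) | C=CC[C@@]12C[C@@H](O)[C@@H](OC(C)=O)[C@@](OC)(C1=O)[C@@H](c1cc(OC)c(OC)c(OC)c1)[C@@H]2C
F6 | step 9 | 4-O-acetyl derivative of 20 | C=CC[C@@]12C[C@@H](OC)[C@@H](OC(C)=O)[C@@](OC)(C1=O)[C@@H](c1cc(OC)c(OC)c(OC)c1)[C@@H]2C
F7 | step 4 | (4R,5R)-2-iodo-4-methyl-5-[3-(triisopropylsilyl)prop-2-yn-1-yl]cyclopent-2-en-1-one (same spatial arrangement as 6) | CC(C)[Si](C(C)C)(C(C)C)C#CC[C@H]1C(=O)C(I)=C[C@@H]1C
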